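## The problem

Compound 14 is an achiral diaryl ether in which both rings are pentasubstituted. Ring A is a hydroquinone with hydroxyls at C1 and C4, bromine at C3 and C5, the ether oxygen at C6 and its only hydrogen at C2. Ring B is a 2,3,5-tribromo-4-hydroxyphenyl group whose only hydrogen is at C6'. There is no stereocentre, so nothing has to be controlled in space and the task is purely regiochemical: five bromines and four oxygens must each find one position. The ether oxygen is flanked by a hydroxyl and a bromine on ring A and by a bromine on ring B, so a late aryl C–O coupling of two hindered, electron-rich, polyhalogenated partners is unattractive. Bromination of a preformed triol ether could not tell C2 from C3 or spare C6'. The sensitive functions are the ring A hydroquinone (oxidised by air in base and by halogens), the five aryl C–Br bonds (lost on hydrogenolysis, with zerovalent metals and by halogen–metal exchange) and three phenols that must be told apart. The enabling feature is that the para oxygens at C1 and C4 make ring A a reduced 1,4-benzoquinone, with the vicinal pair C6 (O-aryl) and C5 (Br) between them. C1, C6, C5 and C4 with their heteroatoms are the four carbons of a squaric acid derivative, C2 and C3 are the two carbons of ethyne, and the C3 bromine can be delivered afterwards as bromide to the quinone.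

## Retrosynthesis

**14 from 13.** The last cut is the O–CH3 bond at C4'. A methyl ether is the one phenol protecting group that should survive an acetylide, 138 °C and strong acid. Benzyl would call for hydrogenolysis next to five C–Br bonds, and an ester would not survive the Grignard step. The forward reaction is a Lewis-acid demethylation that must leave the diaryl ether and the C–Br bonds alone.

**13 from 12.** The C3–Br bond is cut, leading back to quinone 12. Electrophilic bromination of a hydroquinone would have to choose between C2 and C3 against two ortho-directing hydroxyls and risks oxidation. Adding bromide as a nucleophile to the quinone instead uses the C6 aryloxy group as the control element: it donates into the C4 carbonyl, so the C1 carbonyl is the better acceptor and bromide should enter at C3. The addition also delivers the hydroquinone oxidation level with no redox step.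

**12 from 10 (through 11).** The C3–C4 bond of ring A is cut and the ring contracted to cyclobutenone 10, which carries an ethynyl and a hydroxyl group on the same carbon. Against a cut at the diaryl ether, this disconnection removes the whole of ring A and keeps both ring oxygens, the aryloxy group and the C5 bromine on a four-carbon core. The forward reaction must open 10 to ketene 11 and close it to a six-membered, not a five-membered, ring.

**10 from 8 and 9.** The bond between the carbinol carbon (future C1) and the alkyne (future C2) is cut, giving dione 8 and ethynylmagnesium bromide 9. No regiocontrol is asked of the addition, since both ethyne carbons carry hydrogen and either carbinol regioisomer leads to the same 12. Only carbonyl addition in preference to displacement of bromide or aryloxide is required.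

**8 from 7 and 5; 7 from 6.** The bond between the future C6 and the ether oxygen is cut. Forward, it is made as a vinylogous acyl substitution on squaric dibromide 7 by phenol 5, far easier than any aryl–oxygen coupling. The dibromide 7 comes from squaric acid 6 in one step, and its second bromine becomes the C5 bromine.

**5 from 1 through 4, 3 and 2.** Ring B needs its two oxygens distinguished and three bromines placed. In 4-hydroxyphenyl benzoate 1 the oxygens are already different. The free hydroxyl directs two bromines ortho to itself (2, future C3' and C5') and is then methylated (3). Saponification frees the other oxygen (4), which directs the third bromine to its ortho position (5, future C2'). Selective monomethylation of a tribrominated diol was rejected because alkylation would favour the less hindered oxygen, the one that must stay free.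

## Roads not taken

**Alternative 1:** Ring B is built by cycloaddition, forming C1'–C6' and C2'–C3'. Methyl 3-bromo-2-oxo-2H-pyran-5-carboxylate A2 would react with the silyl ketene acetal A3 of a ring A aryl acetate, and decarboxylative aromatisation with loss of the silyloxy group would give benzoate A1.
- Merits: pyrone cycloadditions of this kind are dependable, the ester of A2 polarises the diene so that bromine and aryloxy end up ortho, and A1 is a bench-stable compound.
- Weak points: A1 has one of ring B's three bromines and an ester where the C4' hydroxyl belongs. Degrading the ester to a hydroxyl costs three or four steps. Two bromines must then be placed beside the new hydroxyl while ring A, with two methoxy groups and an open C2, is at least as reactive. A3 comes from an aryl ester enolate that can fragment to a ketene and a phenoxide, and in the aromatisation the aryloxide is a better leaving group than the silyloxy group.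
- Comparison: this road is better in the stability of its intermediates, since the chosen plan has to handle moisture-sensitive squaric halides and a heat-sensitive carbinol. The chosen plan sets against this that both rings leave its key step needing only one bromine and a deprotection, with no electrophilic bromination after the rings are joined.

**Alternative 2:** Ring A is carried as a six-membered carbocycle. Phenol 5 would be attached to a cyclic 1,3-diketone as the vinylogous ester A5, and excess bromine in acetic acid would aromatise it and form three C–Br bonds, giving 2,4,6-tribromo-3-(aryloxy)phenol A4. Oxidative exchange of the bromine para to the hydroxyl for oxygen and reduction would lead to 13.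
- Merits: it is as short as the chosen plan or shorter and uses cheap reagents. The ring A bromines are placed by ortho/para direction with C2 meta to both oxygens, so the regiochemical question of step 9 does not arise. In that respect this road is better.
- Weak points: A5 must survive the hydrogen bromide released before aromatisation, which can cleave it back to 5. Excess bromine meets ring B with its last open position, C6', ortho to the ether oxygen. The oxidation needs a strong oxidant on a molecule carrying an anisole ring. Under- and over-brominated polybromo diaryl ethers would be hard to separate.
- Comparison: against its regiochemical certainty, the chosen plan places each substituent by a discrete bond-forming event, uses no molecular bromine after ring B is attached, and has a neutral thermal key step.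

**Alternative 3:** Ring A is built by cycloaddition, forming C5–C6 and C1–C2. 3,5-Dibromo-4-methoxy-2H-pyran-2-one A7 would react with the silyl ketene acetal A8 of the ring B aryl methoxyacetate, and decarboxylative aromatisation would give the trimethyl ether A6, one global demethylation from 14.
- Merits: it is the most convergent road. All five bromines and four oxygens are in place after the key step, and only one step follows it, against two in the chosen plan.
- Weak points: the new bond at the bromine-bearing pyrone carbon joins it to a fully substituted acetal carbon with a bulky ortho-bromo aryloxy group. The 4-methoxy group makes the pyrone a poorer partner for an electron-rich alkene. A8 derives from the enolate of an ester of an acidic phenol, which can eliminate to a ketene. In the aromatisation, loss of the aryloxide instead of the silyloxy group would erase the ether linkage. A7 must also be made.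
- Comparison: if the cycloaddition went as drawn, this road would be shorter after the key step. The chosen plan sets against it an ether bond made by simple addition–elimination on 7 and never placed on a carbon from which aromatisation can expel it.

Key step: step 8

Remark on the chemistry: cyclobutenone 10 has one stereocentre, is made and used as the racemate, and loses that centre in step 8. Compounds 1, 6 and 9 (as a THF solution) are taken as purchased.

## Route

Step 1
Reactants: 1 4-hydroxyphenyl benzoate
Product: 2 3,5-dibromo-4-hydroxyphenyl benzoate
Conditions: Br2 (2.1 equiv), AcOH, rt
Reagents that add atoms: bromine, BrBr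
Why: Electrophilic aromatic bromination; the free hydroxyl is the only strong donor and directs both bromines to its ortho positions (future C3' and C5'), the para position being blocked by the benzoyloxy group that keeps the second oxygen distinct.

Step 2
Reactants: 2 3,5-dibromo-4-hydroxyphenyl benzoate
Product: 3 3,5-dibromo-4-methoxyphenyl benzoate
Conditions: MeI, K2CO3, acetone, reflux
Reagents that add atoms: iodomethane, CI
Why: Williamson etherification of the acidic 2,6-dibromophenol; the benzoate is untouched by K2CO3 in an aprotic solvent, so only the future C4' oxygen is methylated.

Step 3
Reactants: 3 3,5-dibromo-4-methoxyphenyl benzoate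
Product: 4 3,5-dibromo-4-methoxyphenol
Conditions: NaOH (aq), MeOH/THF, rt; then HCl (aq)
Reagents that add atoms: none
Why: Saponification of the aryl benzoate frees the future ether oxygen; the aryl methyl ether and the C–Br bonds are inert to hydroxide at room temperature.

Step 4
Reactants: 4 3,5-dibromo-4-methoxyphenol
Product: 5 2,3,5-tribromo-4-methoxyphenol
Conditions: Br2 (1.0 equiv), CH2Cl2, 0 °C
Reagents that add atoms: bromine, BrBr
Why: Electrophilic aromatic bromination ortho to the phenol; the para position is occupied, the two ortho positions are equivalent, and the first bromine lowers the reactivity enough for one equivalent of Br2 at 0 °C to stop at the tribromide.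

Step 5
Reactants: 6 squaric acid (3,4-dihydroxycyclobut-3-ene-1,2-dione)
Product: 7 3,4-dibromocyclobut-3-ene-1,2-dione
Conditions: (COBr)2 (2.2 equiv), DMF (cat.), CH2Cl2, reflux
Reagents that add atoms: oxalyl bromide, O=C(Br)C(=O)Br
Why: Vinylogous acid bromide formation through the bromoiminium salt from DMF and oxalyl bromide (Vilsmeier-type activation), the bromide counterpart of the standard squaric dichloride preparation; gas evolution drives it to completion.

Step 6
Reactants: 7 3,4-dibromocyclobut-3-ene-1,2-dione; 5 2,3,5-tribromo-4-methoxyphenol
Product: 8 3-bromo-4-(2,3,5-tribromo-4-methoxyphenoxy)cyclobut-3-ene-1,2-dione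
Conditions: iPr2NEt (1.0 equiv), CH2Cl2, −78 → 0 °C, 5 added slowly to 7 (1.2 equiv)
Reagents that add atoms: none
Why: Addition–elimination of the phenoxide at a vinylogous acyl bromide; the first aryloxy group makes the product a vinylogous ester, less electrophilic than 7, so slow addition to excess 7 at low temperature should stop at monosubstitution.

Step 7
Reactants: 8 3-bromo-4-(2,3,5-tribromo-4-methoxyphenoxy)cyclobut-3-ene-1,2-dione; 9 ethynylmagnesium bromide
Product: 10 rac-2-bromo-4-ethynyl-4-hydroxy-3-(2,3,5-tribromo-4-methoxyphenoxy)cyclobut-2-en-1-one
Conditions: THF, −78 °C; then pH 7 phosphate buffer, −78 °C → rt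
Reagents that add atoms: none
Why: 1,2-Addition of an alkynyl Grignard reagent to a cyclobutenedione carbonyl, expected at the carbonyl next to the aryloxy-bearing carbon because the other one is deactivated as a vinylogous ester. The carbinol centre forms without control, so 10 is racemic, and it is erased in step 8; the buffered cold quench avoids acid-induced loss of the phenol.

Step 8
Reactants: 10 rac-2-bromo-4-ethynyl-4-hydroxy-3-(2,3,5-tribromo-4-methoxyphenoxy)cyclobut-2-en-1-one
Product: 12 2-bromo-3-(2,3,5-tribromo-4-methoxyphenoxy)cyclohexa-2,5-diene-1,4-dione, via enynyl ketene 11 (not isolated)
Conditions: p-xylene (0.01 M, degassed), 138 °C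
Reagents that add atoms: none
Why: On heating, 10 undergoes conrotatory 4π electrocyclic opening of the bond between the carbonyl and carbinol carbons; the hydroxyl, as the donor, rotates outward, so ketene 11 forms with the ethynyl group on the same side as the ketene carbon. That carbon then bonds to the terminal alkyne carbon, closing the six-membered carbocycle of ring A (endo closure onto the triple bond, the ring taking in both alkyne carbons) as a quinone-type diradical, and transfer of the hydroxyl hydrogen to the ring carbon radical gives quinone 12. The closest known reaction type is the Moore rearrangement of 4-alkynyl-4-hydroxycyclobutenones to 1,4-benzoquinones. No stereocentre is formed and the carbinol centre of 10 is destroyed, so its racemic nature is irrelevant. The step needs six- over five-membered closure (bonding to the inner alkyne carbon would give an alkylidenecyclopentenedione), and the hydrogen at the alkyne terminus, which offers no stabilisation to an exocyclic radical, should secure this. No regiocontrol is needed from step 7, because both carbons from ethyne carry hydrogen and either carbinol regioisomer would open and close to the same 12. High dilution and exclusion of oxygen keep the ketene from capture by the tertiary alcohol of a second molecule.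

Step 9
Reactants: 12 2-bromo-3-(2,3,5-tribromo-4-methoxyphenoxy)cyclohexa-2,5-diene-1,4-dione
Product: 13 3,5-dibromo-2-(2,3,5-tribromo-4-methoxyphenoxy)benzene-1,4-diol
Conditions: HBr (33% in AcOH), CH2Cl2, 0 °C → rt, under N2
Reagents that add atoms: hydrogen bromide, Br
Why: Conjugate (1,4-) addition of HBr to a quinone followed by enolisation gives the hydroquinone without a separate redox step. The aryloxy group donates into the carbonyl flanked by bromine, so the other carbonyl is the acceptor and bromide should add β to it, at the CH para to the aryloxy-bearing carbon (C3 of ring A); anhydrous acid avoids hydrolysis of the aryl enol ether.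

Step 10
Reactants: 13 3,5-dibromo-2-(2,3,5-tribromo-4-methoxyphenoxy)benzene-1,4-diol
Product: 14 3,5-dibromo-2-(2,3,5-tribromo-4-hydroxyphenoxy)benzene-1,4-diol
Conditions: BBr3 (excess), CH2Cl2, −78 °C → rt; then H2O
Reagents that add atoms: none
Why: Lewis acid ether cleavage: BBr3 binds the methoxy oxygen and bromide removes the methyl group by SN2; the diaryl ether has no sp3 carbon to attack and the aryl bromides and phenols are inert, as in routine demethylations of methoxylated polybromo diphenyl ethers.

## Compound list

1 | 4-hydroxyphenyl benzoate | O=C(Oc1ccc(O)cc1)c1ccccc1 | starting material
2 | 3,5-dibromo-4-hydroxyphenyl benzoate | O=C(Oc1cc(Br)c(O)c(Br)c1)c1ccccc1 | intermediate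
3 | 3,5-dibromo-4-methoxyphenyl benzoate | COc1c(Br)cc(OC(=O)c2ccccc2)cc1Br | intermediate
4 | 3,5-dibromo-4-methoxyphenol | COc1c(Br)cc(O)cc1Br | intermediate
5 | 2,3,5-tribromo-4-methoxyphenol | COc1c(Br)cc(O)c(Br)c1Br | intermediate
6 | squaric acid (3,4-dihydroxycyclobut-3-ene-1,2-dione) | OC1=C(O)C(=O)C1=O | starting material
7 | 3,4-dibromocyclobut-3-ene-1,2-dione | BrC1=C(Br)C(=O)C1=O | intermediate
8 | 3-bromo-4-(2,3,5-tribromo-4-methoxyphenoxy)cyclobut-3-ene-1,2-dione | O=C1C(=O)C(Oc2cc(Br)c(OC)c(Br)c2Br)=C1Br | intermediate
9 | ethynylmagnesium bromide | C#C[Mg]Br | starting material
10 | rac-2-bromo-4-ethynyl-4-hydroxy-3-(2,3,5-tribromo-4-methoxyphenoxy)cyclobut-2-en-1-one (racemate, one stereocentre, not specified) | O=C1C(Br)=C(Oc2cc(Br)c(OC)c(Br)c2Br)C1(O)C#C | intermediate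
11 | (3Z)-2-bromo-4-hydroxy-3-(2,3,5-tribromo-4-methoxyphenoxy)hexa-1,3-dien-5-yn-1-one (enynyl ketene, not isolated) | O=C=C(Br)/C(Oc1cc(Br)c(OC)c(Br)c1Br)=C(/O)C#C | intermediate
12 | 2-bromo-3-(2,3,5-tribromo-4-methoxyphenoxy)cyclohexa-2,5-diene-1,4-dione | O=C1C=CC(=O)C(Oc2cc(Br)c(OC)c(Br)c2Br)=C1Br | intermediate
13 | 3,5-dibromo-2-(2,3,5-tribromo-4-methoxyphenoxy)benzene-1,4-diol | Oc1cc(Br)c(O)c(Br)c1Oc1cc(Br)c(OC)c(Br)c1Br | intermediate
14 | 3,5-dibromo-2-(2,3,5-tribromo-4-hydroxyphenoxy)benzene-1,4-diol | Oc1cc(Br)c(O)c(Br)c1Oc1cc(Br)c(O)c(Br)c1Br | target

## Step count and least certain steps

Total: 10 steps. Longest linear sequence: 9 steps (steps 1–4, then 6–10, from 1 to 14); step 5 is a one-step side branch from 6.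

**Step 8 (key step).** The ketene may close onto the inner alkyne carbon to a five-membered ring, be acylated by the tertiary hydroxyl of another molecule, or the carbinol may lose the phenol thermally before it opens. The fallback sets out from 8 and returns at 12. Vinylmagnesium bromide is added to 8 in place of 9 to give racemic 2-bromo-4-ethenyl-4-hydroxy-3-(2,3,5-tribromo-4-methoxyphenoxy)cyclobut-2-en-1-one F1. Heating F1 in toluene should open it to a dienylketene that can close only by 6π electrocyclisation, and tautomerisation gives 3-bromo-2-(2,3,5-tribromo-4-methoxyphenoxy)benzene-1,4-diol F2. Oxidation of F2 with Ag2O gives 12.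

**Step 7.** The acetylide may attack the aryloxy- or bromine-bearing ring carbon by addition–elimination instead of the carbonyl, and the carbinol may lose the phenol during work-up. The fallback sets out from 7 and returns at 10 by reversing the order of the two bond formations. Reagent 9 is added to 7 at −78 °C, where no aryloxide leaving group is present and neither carbonyl is deactivated, to give racemic 2,3-dibromo-4-ethynyl-4-hydroxycyclobut-2-en-1-one F3. In F3 only the bromine β to the carbonyl is activated, so 5 with K2CO3 in MeCN should displace it by addition–elimination and give 10 as a single regioisomer.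

**Step 9.** Regioselectivity may be poor, because the ring bromine directs bromide to the other CH. Redox exchange between product and unreacted quinone may lead to over-bromination, and bromide may displace the aryloxide. The fallback sets out from 12 and returns at 13. Reductive acetylation (Zn, Ac2O, NaOAc) gives 2-bromo-3-(2,3,5-tribromo-4-methoxyphenoxy)-1,4-phenylene diacetate F4. Electrophilic bromination (Br2, FeBr3 cat., CH2Cl2) is then directed by the aryloxy group, the only strong donor left, to its para position and gives 3,5-dibromo-2-(2,3,5-tribromo-4-methoxyphenoxy)-1,4-phenylene diacetate F5. Acid methanolysis (HCl, MeOH) of F5 gives 13.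

**Step 5.** Conversion of the insoluble diacid may be incomplete, and the moisture-sensitive dibromide may hydrolyse or decompose on isolation. The fallback sets out from 6 and returns at 7. Silylation of 6 with (Me3Si)2NH gives 3,4-bis(trimethylsilyloxy)cyclobut-3-ene-1,2-dione F6, which is soluble in CH2Cl2. Treatment of F6 with (COBr)2 should give 7 with only volatile by-products, and 7 is then used crude in step 6.

## Further compounds

F1 | step 8 | rac-2-bromo-4-ethenyl-4-hydroxy-3-(2,3,5-tribromo-4-methoxyphenoxy)cyclobut-2-en-1-one | O=C1C(Br)=C(Oc2cc(Br)c(OC)c(Br)c2Br)C1(O)C=C
F2 | step 8 | 3-bromo-2-(2,3,5-tribromo-4-methoxyphenoxy)benzene-1,4-diol | Oc1ccc(O)c(Br)c1Oc1cc(Br)c(OC)c(Br)c1Br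
F3 | step 7 | rac-2,3-dibromo-4-ethynyl-4-hydroxycyclobut-2-en-1-one | O=C1C(Br)=C(Br)C1(O)C#C
F4 | step 9 | 2-bromo-3-(2,3,5-tribromo-4-methoxyphenoxy)-1,4-phenylene diacetate | CC(=O)Oc1ccc(OC(C)=O)c(Oc2cc(Br)c(OC)c(Br)c2Br)c1Br
F5 | step 9 | 3,5-dibromo-2-(2,3,5-tribromo-4-methoxyphenoxy)-1,4-phenylene diacetate | CC(=O)Oc1c(Br)cc(OC(C)=O)c(Oc2cc(Br)c(OC)c(Br)c2Br)c1Br
F6 | step 5 | 3,4-bis(trimethylsilyloxy)cyclobut-3-ene-1,2-dione | C[Si](C)(C)OC1=C(O[Si](C)(C)C)C(=O)C1=O
A1 | alternative 1 | methyl 3-bromo-4-(2,4-dibromo-3,6-dimethoxyphenoxy)benzoate | COC(=O)c1ccc(Oc2c(OC)cc(Br)c(OC)c2Br)c(Br)c1
A2 | alternative 1 | methyl 3-bromo-2-oxo-2H-pyran-5-carboxylate | COC(=O)C1=COC(=O)C(Br)=C1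
A3 | alternative 1 | tert-butyl{[1-(2,4-dibromo-3,6-dimethoxyphenoxy)ethenyl]oxy}dimethylsilane | C=C(O[Si](C)(C)C(C)(C)C)Oc1c(OC)cc(Br)c(OC)c1Br
A4 | alternative 2 | 2,4,6-tribromo-3-(2,3,5-tribromo-4-methoxyphenoxy)phenol | Oc1c(Br)cc(Br)c(Oc2cc(Br)c(OC)c(Br)c2Br)c1Br
A5 | alternative 2 | 3-(2,3,5-tribromo-4-methoxyphenoxy)cyclohex-2-en-1-one | O=C1C=C(Oc2cc(Br)c(OC)c(Br)c2Br)CCC1
A6 | alternative 3 | 1,3-dibromo-2,5-dimethoxy-4-(2,3,5-tribromo-4-methoxyphenoxy)benzene | COc1cc(Br)c(OC)c(Br)c1Oc1cc(Br)c(OC)c(Br)c1Br
A7 | alternative 3 | 3,5-dibromo-4-methoxy-2H-pyran-2-one | O=C1OC=C(Br)C(OC)=C1Br
A8 | alternative 3 | tert-butyl{[2-methoxy-1-(2,3,5-tribromo-4-methoxyphenoxy)ethenyl]oxy}dimethylsilane (alkene geometry not specified) | COC=C(O[Si](C)(C)C(C)(C)C)Oc1cc(Br)c(OC)c(Br)c1Br
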